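The one constant you inherit at this bench is K. The north-east run at 25.0 h reads 72.7% J and 29.9% Q, and c(E) is the charge less the J formed, so K comes to 1.83 /M, the equilibrium constant c(J)/(c(Q)·c(E)) of Q + E ⇌ J. That is a reading, made from numbers that scatter by 1 percentage point. The west run, where Q exceeds E, reads 1.83 /M. In logarithms the rule is short: at equilibrium the logarithm of c(J)/c(Q) equals that of K·c(E), so with K held, one power of ten in free E is one power of ten in the equilibrium ratio.

| flask | Q | E | remark | time |
|---|---|---|---|---|
| north | 0.36 M | 0.869 M (in portions, 4) | run made earlier; portions every 12 min |  |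
| west | 2.4 M | 0.869 M (in portions, 4) | run made earlier; portions every 12 min |  |
| north-east | 0.79 M | 1.9 M (in portions, 4) | run made earlier; portions every 12 min |  |
| summer | 3.0 M | 0.869 M (in portions, 4) | the portions of E follow each other after 12 min, the first at the start | 25 h |
| autumn | 1.2 M | 0.869 M (in portions, 4) | the portions of E follow each other after 4.0 min, the first at the start | 25 h |
| spring | 0.79 M | 2.50 M (in portions, 4) | the portions of E follow each other after 40 min, the first at the start | 25 h |
| dusk | 2.5 M | 2.50 M (in portions, 4) | the portions of E follow each other after 6.0 min, the first at the start | 25 h |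
| dawn | 0.79 M | 0.869 M (in portions, 4) | the portions of E follow each other after 12 min, the first at the start | 25 h |
| winter | 0.40 M | 0.869 M (in portions, 4) | the portions of E follow each other after 20 min, the first at the start | 25 h |

| run | time / h | J / % | Q / % |
|---|---|---|---|
| north | 5.00 | 45.4 | 53.4 |
| north | 10.0 | 51.8 | 46.9 |
| north | 15.0 | 53.1 | 45.8 |
| north | 20.0 | 53.3 | 44.6 |
| north | 25.0 | 54.2 | 44.9 |
| west | 5.00 | 26.7 | 72.2 |
| west | 10.0 | 28.1 | 71.5 |
| west | 15.0 | 26.9 | 72.2 |
| west | 20.0 | 26.9 | 69.5 |
| west | 25.0 | 27.3 | 69.6 |
| north-east | 5.00 | 67.6 | 32.4 |
| north-east | 10.0 | 71.3 | 28.1 |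
| north-east | 15.0 | 71.1 | 29.0 |
| north-east | 20.0 | 70.7 | 28.8 |
| north-east | 25.0 | 72.7 | 29.9 |

(readings scatter by 1 percentage point)

- all flasks from highest to lowest amount of J, in percent of the Q charged, at 25 h (summer / autumn / spring / dusk / dawn / winter)
- the amount of J, in percent of the Q charged of the flask you put first, at 25 h
- the amount of J, in percent of the Q charged of the flask you put last, at 25 h

When you arrive, expect Q, E and J near rest, with little X: at 25.0 h the west run's readings of Q and J leave 3.1 points unaccounted for, less than the J itself. Leave the portion timing alone. Even in spring, whose portions stand furthest apart, the last portion is in after 2.00 h, far earlier than 25 h, and the J reading of the north-east run moved by 1.4 points from 10.0 h to 25.0 h.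

With this K, the balance of the charges gives me 77.6% J for spring. For summer, where E is the limiting reagent, it gives 23.4%. The forecast orders the flasks spring > dusk > winter > dawn > autumn > summer, with 77% first and 23% last, holding that “Portion spacing of minutes cannot matter at 25 h”. My spring figure stands above its own, and my summer figure matches.

    Q + E ⇌ J (K = 1.80 /M, k = 0.262 /M/h)
    Q → X (k = 0.00114 /h)

The flasks end as spring > dusk > winter > dawn > autumn > summer, from 76.7% in spring to 23.2% in summer, and the dosing makes no difference to spring's J. Spring keeps 1.89 M of E free, so K·c(E) is 3.47, beside a J-to-Q ratio of 3.41. A neighbour of spring charged with 2.0 M of Q keeps 1.16 M of E free, so K·c(E) there is 2.13, and that neighbour holds 66.9% J against 32.0% Q, a ratio of 2.09.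

The data were generated by integration for an exercise, noise included.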